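**Retrosynthetic overview**

1. Target ⇒ (3R,3'R,6'R)-lutein + vinyl palmitate. The ester C–O bond at C3 is made last and site-selectively; the allylic C3'–OH stays free and no protecting group is used on either hydroxyl.
2. Lutein ⇒ C15 (ε end) + C10 + C15 (β end): two Wittig olefinations on 2,7-dimethylocta-2,4,6-trienedial (C11'=C12' first, then C11=C12).
3. Both C15 phosphonium salts ⇒ (vinyl Grignard, then Ph3P·HBr) ⇒ the two enantiomers of trans-3-hydroxy-α-ionone. The (3R,6R) enantiomer is the ε end as it stands; the (3S,6S) enantiomer becomes the (3R)-β end by a base-mediated shift of the ring double bond (C3 is untouched, only its CIP label changes).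
4. rac-trans-3-Hydroxy-α-ionone ⇒ lipase resolution; it comes from trans-selective hydride reduction of 3-oxo-α-ionone ketal, made by allylic oxidation of (±)-α-ionone ketal.
5. Ring order: no ring is built. Both six-membered rings come from α-ionone, and the β ring is derived from the ε-type ring in the isomerisation step.

Assumption: Burkholderia cepacia lipase follows the usual secondary-alcohol rule on these rings with the CH2–CMe2 flank as the large group, so the carbinol arrangement of the (3R)-β ring (labelled 3S in the ε/α ring) is acylated fast and the (3R)-ε arrangement is left.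

**Route**

Step 1
Reactants: 1 (±)-α-ionone
Product: 2 α-ionone ethylene ketal
Conditions: HOCH2CH2OH (3 equiv), HC(OEt)3 (1.5 equiv), p-TsOH·H2O (2 mol%), rt, 16 h
Reagents that add atoms: ethylene glycol, OCCO
Why: Acid-catalysed ketalisation (orthoester as water scavenger) masks the side-chain ketone so that only one carbonyl is present in the hydride step; at room temperature the 7,8-double bond stays in place and C6 is untouched.

Step 2
Reactants: 2 α-ionone ethylene ketal
Product: 3 3-oxo-α-ionone ethylene ketal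
Conditions: t-BuOOH (70% aq., 6 equiv), aq. NaOCl (4 equiv), K2CO3 (0.2 equiv), MeCN, −5 → 0 °C
Reagents that add atoms: tert-butyl hydroperoxide, CC(C)(C)OO
Why: Radical allylic C–H oxidation (tert-butylperoxyl chain, allylic peroxide collapsing to the enone) attacks the only unhindered allylic methylene, C3, because the tertiary C6–H is screened by the gem-dimethyl group and the side chain.

Step 3
Reactants: 3 3-oxo-α-ionone ethylene ketal
Product: 5 rac-trans-3-hydroxy-α-ionone, via hydroxy ketal 4 (not isolated)
Conditions: K[(sec-Bu)3BH] (1.2 equiv), THF, −78 °C; then 0.5 M aq. HCl, THF, 0 °C, 30 min; SiO2 (minor cis isomer removed)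
Reagents that add atoms: water, O
Why: Diastereoselective 1,2-hydride reduction of the β,β-disubstituted enone: with the C6 side chain pseudo-axial, the C1 methyl syn-axial to C3 blocks one face, so the bulky borohydride enters from the other and places the new C3–OH trans to the side chain (the (3R,6R)/(3S,6S) pair); dilute acid then hydrolyses the allylic ketal (acetal hydrolysis) much faster than it can ionise the allylic alcohol.

Step 4
Reactants: 5 rac-trans-3-hydroxy-α-ionone
Product: 6 (3R,6R)-3-hydroxy-α-ionone (recovered alcohol) plus 7 (3S,6S)-3-acetoxy-α-ionone (both isolated)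
Conditions: Burkholderia cepacia lipase (immobilised), vinyl acetate (3 equiv), t-BuOMe, 30 °C, to 50% conversion; SiO2
Reagents that add atoms: vinyl acetate, C=COC(C)=O
Why: Lipase-catalysed kinetic resolution by irreversible transesterification: only the (3S,6S) carbinol is acetylated and the (3R,6R) enantiomer stays as the alcohol, so the absolute configuration of C3'/C6' (in 6) and of the future C3 (in 7) is fixed here and both halves of the racemate are used.

Step 5
Reactants: 7 (3S,6S)-3-acetoxy-α-ionone
Product: 9 (3R)-3-hydroxy-β-ionone, via (3S,6S)-3-hydroxy-α-ionone 8 (not isolated)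
Conditions: KOH (2 equiv), MeOH, 25 → 45 °C, N2
Reagents that add atoms: none
Why: Saponification followed by base-mediated alkene isomerisation (vinylogous enolisation at C6, reprotonation at C4) moves the ring double bond into conjugation with the enone; no bond to C3 is made or broken, and the descriptor changes from S to R only because C2 outranks C4 once C4 is sp3.

Step 6
Reactants: 9 (3R)-3-hydroxy-β-ionone
Product: 10 β-end vinyl carbinol
Conditions: CH2=CHMgBr (2.5 equiv), THF, −20 → 0 °C; aq. NH4Cl
Reagents that add atoms: vinylmagnesium bromide, C=C[Mg]Br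
Why: Grignard 1,2-addition to the methyl ketone after the first equivalent has deprotonated the hydroxyl; the new tertiary carbinol forms as both epimers and is erased in step 7.

Step 7
Reactants: 10 β-end vinyl carbinol
Product: 11 β-end C15 phosphonium bromide
Conditions: Ph3P·HBr (1.05 equiv), MeOH, rt, 16 h; crystallise from EtOAc (9E isomer)
Reagents that add atoms: triphenylphosphine hydrobromide, [Br-].[PH+](c1ccccc1)(c1ccccc1)c1ccccc1
Why: SN1-type allylic transposition: the tertiary doubly allylic alcohol ionises to a pentadienyl cation that PPh3 captures at the unhindered terminus, giving the conjugated (E,E)-dienyl phosphonium salt, while the homoallylic ring hydroxyl does not ionise.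

Step 8
Reactants: 6 (3R,6R)-3-hydroxy-α-ionone
Product: 12 ε-end vinyl carbinol
Conditions: CH2=CHMgBr (2.5 equiv), THF, −20 → 0 °C; aq. NH4Cl
Reagents that add atoms: vinylmagnesium bromide, C=C[Mg]Br
Why: Grignard 1,2-addition to the methyl ketone at low temperature, where addition outruns enolisation at C6; C3 and C6 are untouched and the new carbinol centre is erased in step 9.

Step 9
Reactants: 12 ε-end vinyl carbinol
Product: 13 ε-end C15 phosphonium bromide
Conditions: Ph3P·HBr (1.0 equiv), CH2Cl2, 0 °C, 1–2 h; precipitate with Et2O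
Reagents that add atoms: triphenylphosphine hydrobromide, [Br-].[PH+](c1ccccc1)(c1ccccc1)c1ccccc1
Why: The same SN1-type allylic transposition: the tertiary doubly allylic carbinol ionises far faster than the secondary ring allylic alcohol, and the non-nucleophilic solvent, low temperature and short time keep C3 from forming an ether or epimerising.

Step 10
Reactants: 13 ε-end C15 phosphonium bromide; 14 C10 dialdehyde (3 equiv)
Product: 17 all-E C25 hydroxy aldehyde, via ε-ylide 15 (not isolated), via 8Z-aldehyde 16 (not isolated)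
Conditions: NaOMe (1.1 equiv, slow addition), CH2Cl2/MeOH, −10 °C → rt; then EtOAc, reflux, N2, dark, 3 h; SiO2 (excess 14 recovered)
Reagents that add atoms: none
Why: Wittig olefination: the semistabilised allylic ylide condenses with one formyl group of the excess dialdehyde (the second is deactivated once the first has reacted), and the E/Z mixture at the new double bond is equilibrated thermally to the all-E hexaenal; no stereocentre is touched.

Step 11
Reactants: 11 β-end C15 phosphonium bromide (1.3 equiv); 17 all-E C25 hydroxy aldehyde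
Product: 20 (3R,3'R,6'R)-lutein, via β-ylide 18 (not isolated), via 11Z-lutein 19 (not isolated)
Conditions: NaOMe (1.5 equiv), CH2Cl2/MeOH, 0 °C → rt; then heptane/EtOH, reflux, N2, dark, 6 h; crystallise
Reagents that add atoms: none
Why: Wittig olefination forms the C11=C12 bond with both hydroxyls free; thermal Z → E isomerisation and crystallisation give the all-E polyene with C3, C3' and C6' unchanged.

Step 12
Reactants: 20 (3R,3'R,6'R)-lutein; 21 vinyl palmitate (2 equiv)
Product: 22 lutein 3-O-palmitate (target)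
Conditions: Burkholderia cepacia lipase (immobilised), toluene, 4 Å molecular sieves, 40 °C, Ar, dark; stop when 20 is consumed; SiO2
Reagents that add atoms: none
Why: Proposed new method: site-selective lipase transesterification of an unprotected C40 diol with a long-chain vinyl ester. The palmitoyl-serine acyl-enzyme (formed irreversibly, acetaldehyde leaves) is attacked only by a carbinol that fits the stereospecificity pocket. The two carbinols of 20 are locally mirror-image: C3 (homoallylic, equatorial) has the arrangement acylated fast in step 4, and C3' (allylic, pseudo-axial) is the arrangement the same enzyme left untouched there. The ester C–O bond should therefore form at C3 alone, with every stereocentre unchanged. The closest known reaction types are lipase kinetic resolution of 3-hydroxyionones and unselective lipase esterification of xanthophylls to diesters.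

**Compound list**

1 | (±)-α-ionone, (E)-4-(2,6,6-trimethylcyclohex-2-en-1-yl)but-3-en-2-one (racemic) | CC(=O)/C=C/C1C(C)=CCCC1(C)C | starting material
2 | α-ionone ethylene ketal, 2-methyl-2-[(E)-2-(2,6,6-trimethylcyclohex-2-en-1-yl)ethenyl]-1,3-dioxolane (racemic) | CC1(/C=C/C2C(C)=CCCC2(C)C)OCCO1 | intermediate
3 | 3-oxo-α-ionone ethylene ketal, 3,5,5-trimethyl-4-[(E)-2-(2-methyl-1,3-dioxolan-2-yl)ethenyl]cyclohex-2-en-1-one (racemic) | CC1(/C=C/C2C(C)=CC(=O)CC2(C)C)OCCO1 | intermediate
4 | rac-trans-3-hydroxy-α-ionone ethylene ketal, (1RS,4RS)-3,5,5-trimethyl-4-[(E)-2-(2-methyl-1,3-dioxolan-2-yl)ethenyl]cyclohex-2-en-1-ol (racemate, (1R,4R) enantiomer drawn) | CC1(/C=C/[C@H]2C(C)=C[C@H](O)CC2(C)C)OCCO1 | intermediate (not isolated)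
5 | rac-trans-3-hydroxy-α-ionone, (E)-4-[(1RS,4RS)-4-hydroxy-2,6,6-trimethylcyclohex-2-en-1-yl]but-3-en-2-one (racemate, (1R,4R) enantiomer drawn) | CC(=O)/C=C/[C@H]1C(C)=C[C@H](O)CC1(C)C | intermediate
6 | (3R,6R)-3-hydroxy-α-ionone, (E)-4-[(1R,4R)-4-hydroxy-2,6,6-trimethylcyclohex-2-en-1-yl]but-3-en-2-one | CC(=O)/C=C/[C@H]1C(C)=C[C@H](O)CC1(C)C | intermediate
7 | (3S,6S)-3-acetoxy-α-ionone, (1S,4S)-3,5,5-trimethyl-4-[(1E)-3-oxobut-1-en-1-yl]cyclohex-2-en-1-yl acetate | CC(=O)/C=C/[C@@H]1C(C)=C[C@@H](OC(C)=O)CC1(C)C | intermediate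
8 | (3S,6S)-3-hydroxy-α-ionone, (E)-4-[(1S,4S)-4-hydroxy-2,6,6-trimethylcyclohex-2-en-1-yl]but-3-en-2-one | CC(=O)/C=C/[C@@H]1C(C)=C[C@@H](O)CC1(C)C | intermediate (not isolated)
9 | (3R)-3-hydroxy-β-ionone, (E)-4-[(4R)-4-hydroxy-2,6,6-trimethylcyclohex-1-en-1-yl]but-3-en-2-one | CC(=O)/C=C/C1=C(C)C[C@@H](O)CC1(C)C | intermediate
10 | β-end vinyl carbinol, (1R)-4-[(1E)-3-hydroxy-3-methylpenta-1,4-dien-1-yl]-3,5,5-trimethylcyclohex-3-en-1-ol (both epimers at the tertiary carbinol) | C=CC(C)(O)/C=C/C1=C(C)C[C@@H](O)CC1(C)C | intermediate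
11 | β-end C15 phosphonium bromide, [(2E,4E)-5-[(4R)-4-hydroxy-2,6,6-trimethylcyclohex-1-en-1-yl]-3-methylpenta-2,4-dien-1-yl]triphenylphosphonium bromide | [Br-].c1ccccc1[P+](c1ccccc1)(c1ccccc1)C/C=C(C)/C=C/C1=C(C)C[C@@H](O)CC1(C)C | intermediate
12 | ε-end vinyl carbinol, (1R,4R)-4-[(1E)-3-hydroxy-3-methylpenta-1,4-dien-1-yl]-3,5,5-trimethylcyclohex-2-en-1-ol (both epimers at the tertiary carbinol) | C=CC(C)(O)/C=C/[C@H]1C(C)=C[C@H](O)CC1(C)C | intermediate
13 | ε-end C15 phosphonium bromide, [(2E,4E)-5-[(1R,4R)-4-hydroxy-2,6,6-trimethylcyclohex-2-en-1-yl]-3-methylpenta-2,4-dien-1-yl]triphenylphosphonium bromide | [Br-].c1ccccc1[P+](c1ccccc1)(c1ccccc1)C/C=C(C)/C=C/[C@H]1C(C)=C[C@H](O)CC1(C)C | intermediate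
14 | C10 dialdehyde, (2E,4E,6E)-2,7-dimethylocta-2,4,6-trienedial | O=C/C(C)=C/C=C/C=C(C)/C=O | starting material
15 | ε-ylide, the triphenylphosphonium ylide formed from 13 by loss of HBr | c1ccccc1[P+](c1ccccc1)(c1ccccc1)[CH-]/C=C(C)/C=C/[C@H]1C(C)=C[C@H](O)CC1(C)C | intermediate (not isolated)
16 | 8Z-aldehyde, (2E,4E,6E,8Z,10E,12E)-13-[(1R,4R)-4-hydroxy-2,6,6-trimethylcyclohex-2-en-1-yl]-2,7,11-trimethyltrideca-2,4,6,8,10,12-hexaenal | O=C/C(C)=C/C=C/C=C(C)/C=C\C=C(C)\C=C\[C@H]1C(C)=C[C@H](O)CC1(C)C | intermediate (not isolated)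
17 | all-E C25 hydroxy aldehyde, (2E,4E,6E,8E,10E,12E)-13-[(1R,4R)-4-hydroxy-2,6,6-trimethylcyclohex-2-en-1-yl]-2,7,11-trimethyltrideca-2,4,6,8,10,12-hexaenal | O=C/C(C)=C/C=C/C=C(C)/C=C/C=C(C)/C=C/[C@H]1C(C)=C[C@H](O)CC1(C)C | intermediate
18 | β-ylide, the triphenylphosphonium ylide formed from 11 by loss of HBr | c1ccccc1[P+](c1ccccc1)(c1ccccc1)[CH-]/C=C(C)/C=C/C1=C(C)C[C@@H](O)CC1(C)C | intermediate (not isolated)
19 | 11Z-lutein, (3R,3'R,6'R)-β,ε-carotene-3,3'-diol with Z geometry at C11=C12 only | O[C@@H]1CC(C)=C(\C=C\C(C)=C\C=C/C(C)=C/C=C/C=C(C)/C=C/C=C(C)/C=C/[C@H]2C(C)=C[C@H](O)CC2(C)C)C(C)(C)C1 | intermediate (not isolated)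
20 | (3R,3'R,6'R)-lutein, all-E (3R,3'R,6'R)-β,ε-carotene-3,3'-diol | O[C@@H]1CC(C)=C(/C=C/C(C)=C/C=C/C(C)=C/C=C/C=C(C)/C=C/C=C(C)/C=C/[C@H]2C(C)=C[C@H](O)CC2(C)C)C(C)(C)C1 | intermediate
21 | vinyl palmitate, ethenyl hexadecanoate | CCCCCCCCCCCCCCCC(=O)OC=C | starting material
22 | lutein 3-O-palmitate, all-E (3R,3'R,6'R)-3'-hydroxy-β,ε-caroten-3-yl hexadecanoate | CCCCCCCCCCCCCCCC(=O)O[C@@H]1CC(C)=C(/C=C/C(C)=C/C=C/C(C)=C/C=C/C=C(C)/C=C/C=C(C)/C=C/[C@H]2C(C)=C[C@H](O)CC2(C)C)C(C)(C)C1 | target

**Step count and risks**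

Total step count: 12. Longest linear sequence: 9 steps (1, 2, 3, 4, 5, 6, 7, 11, 12; the ε branch 1, 2, 3, 4, 8, 9, 10, 11, 12 is equally long).

The three steps most likely to fail:

Step 12 (the proposed new step). The enzyme may accept the C40 substrate slowly or discriminate the two carbinols incompletely, giving the 3'-monoester and the diester beside 22. The fallback uses known chemistry, sets out from 11 and comes back to the route at 22, bypassing 18, 19 and 20. Salt 11 is acylated on its only hydroxyl with palmitoyl chloride and pyridine (cat. DMAP, CH2Cl2, 0 °C) to give the 3-palmitoyloxy C15 phosphonium bromide F1. F1 is condensed with aldehyde 17 under neutral epoxide Wittig conditions (1,2-epoxybutane, CH2Cl2/2-propanol, 60 °C), which spare the ester, through the palmitoyloxy ylide F2. The Z portion of the product, the 11Z isomer of the target F3, is converted by the same thermal isomerisation as in step 11, giving 22 with the C3'–OH never exposed to an acylating agent.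

Step 9. The ring allylic alcohol of 12 may ionise under Ph3P·HBr (epimerisation at C3, bromide or ether formation), or the cation may lose the C6 proton. The fallback sets out from 6 and comes back at 13, forming the phosphonium salt without acid. A Horner–Wadsworth–Emmons reaction of 6 with triethyl phosphonoacetate (NaH, 2.2 equiv, THF, 0 °C → rt; 9E isomer separated) gives the ethyl dienoate F4. Reduction with i-Bu2AlH (CH2Cl2, −78 °C) gives the primary allylic alcohol F5. CBr4/PPh3 (CH2Cl2, −30 °C) converts only the primary allylic hydroxyl into the allylic bromide F6. PPh3 in EtOAc at rt then gives 13 by simple SN2 quaternisation.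

Step 4. The enantioselectivity on the allylic carbinol may be too low, or the sense may be opposite to the assumption. The fallback sets out from 5 and comes back at 6 and, through 8, at 9. Racemate 5 is separated by preparative supercritical-fluid chromatography on a chiral stationary phase (amylose tris(3,5-dimethylphenylcarbamate), CO2/MeOH) into 6 and its enantiomer 8, with absolute configuration assigned by Mosher ester analysis. Compound 8 is then isomerised with KOH/MeOH exactly as in step 5 to give 9. No new compound arises.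

Further compounds

F1 | step 12 | [(2E,4E)-5-[(4R)-4-(hexadecanoyloxy)-2,6,6-trimethylcyclohex-1-en-1-yl]-3-methylpenta-2,4-dien-1-yl]triphenylphosphonium bromide | [Br-].c1ccccc1[P+](c1ccccc1)(c1ccccc1)C/C=C(C)/C=C/C1=C(C)C[C@@H](OC(=O)CCCCCCCCCCCCCCC)CC1(C)C
F2 | step 12 | triphenylphosphonium ylide formed from F1 by loss of HBr | c1ccccc1[P+](c1ccccc1)(c1ccccc1)[CH-]/C=C(C)/C=C/C1=C(C)C[C@@H](OC(=O)CCCCCCCCCCCCCCC)CC1(C)C
F3 | step 12 | 11Z isomer of 22, (3R,3'R,6'R)-3'-hydroxy-β,ε-caroten-3-yl hexadecanoate with Z geometry at C11=C12 only | CCCCCCCCCCCCCCCC(=O)O[C@@H]1CC(C)=C(\C=C\C(C)=C\C=C/C(C)=C/C=C/C=C(C)/C=C/C=C(C)/C=C/[C@H]2C(C)=C[C@H](O)CC2(C)C)C(C)(C)C1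
F4 | step 9 | ethyl (2E,4E)-5-[(1R,4R)-4-hydroxy-2,6,6-trimethylcyclohex-2-en-1-yl]-3-methylpenta-2,4-dienoate | CCOC(=O)/C=C(C)/C=C/[C@H]1C(C)=C[C@H](O)CC1(C)C
F5 | step 9 | (2E,4E)-5-[(1R,4R)-4-hydroxy-2,6,6-trimethylcyclohex-2-en-1-yl]-3-methylpenta-2,4-dien-1-ol | OC/C=C(C)/C=C/[C@H]1C(C)=C[C@H](O)CC1(C)C
F6 | step 9 | (1R,4R)-4-[(1E,3E)-5-bromo-3-methylpenta-1,3-dien-1-yl]-3,5,5-trimethylcyclohex-2-en-1-ol | BrC/C=C(C)/C=C/[C@H]1C(C)=C[C@H](O)CC1(C)C
F0 | step 4 | none | none
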